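**Retrosynthetic overview**
- The target acid comes from its 2,4,6-trimethylbenzyl ester by hydrogenolysis. This benzyl-type group has no aromatic C–H that an iridium borylation catalyst can reach.
- Key disconnection: the aryl C4–O bond of ring B, not the crowded acyl C–O bond. The ring A acid acts as O-nucleophile towards C4–H of ring B, through a one-pot C–H borylation and aerobic copper acyloxylation.
- Each heptyl chain comes from ArCH3 plus 1-bromohexane, by lateral lithiation of a commercial o-toluic acid.
- No ring is formed, since both benzene rings are bought intact. The order is side chains, then the depside C–O bond, then deprotection.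

Assumption: the SMILES holds no stereocentre and no stereogenic double bond, so the target is achiral and no stereocontrol is needed.

**Step 1**
Reactants: 1 2,4-dimethoxy-6-methylbenzoic acid; 2 1-bromohexane
Product: 4 2-heptyl-4,6-dimethoxybenzoic acid, via dilithiated dimethoxytoluic acid 3 (not isolated)
Conditions: LiN(iPr)2 (2.2 equiv, commercial solution), THF, −78 to 0 °C, 1 h; 2 (1.1 equiv), −78 °C to rt; aq HCl work-up, acid/base extraction
Reagents that add atoms: none
Why: Lateral (benzylic) lithiation of an o-toluic acid gives the carboxylate-stabilised dianion, which is alkylated by SN2 with a primary bromide; the amide base is too weak to lithiate the ring C–H between the two methoxy groups, so only the CH3 reacts, and no stereocentre is formed.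

**Step 2**
Reactants: 5 2-methoxy-6-methylbenzoic acid; 2 1-bromohexane
Product: 8 2,4,6-trimethylbenzyl 2-heptyl-6-methoxybenzoate, via dilithiated methoxytoluic acid 6 (not isolated), via lithium 2-heptyl-6-methoxybenzoate 7 (not isolated)
Conditions: LiN(iPr)2 (2.2 equiv), THF, −78 to 0 °C; 2 (1.1 equiv), −78 °C to rt; evaporate THF and amine; 2,4,6-trimethylbenzyl chloride (1.3 equiv), NaI (10 mol %), DMF, 50 °C, 12 h
Reagents that add atoms: 2,4,6-trimethylbenzyl chloride, Cc1cc(C)c(CCl)c(C)c1
Why: The same lateral lithiation and SN2 alkylation is followed by iodide-catalysed SN2 O-alkylation of the lithium carboxylate left in the flask, an esterification at oxygen that the two ortho groups beside the acyl carbon do not slow.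

**Step 3**
Reactants: 8 2,4,6-trimethylbenzyl 2-heptyl-6-methoxybenzoate; 4 2-heptyl-4,6-dimethoxybenzoic acid
Product: 10 2,4,6-trimethylbenzyl 4-[(2-heptyl-4,6-dimethoxybenzoyl)oxy]-2-heptyl-6-methoxybenzoate, via aryl pinacol boronate 9 (not isolated)
Conditions: [Ir(OMe)(cod)]2 (1.5 mol %), 4,4'-di-tert-butyl-2,2'-bipyridine (3 mol %), B2pin2 (1.0 equiv), MTBE, 80 °C (sealed), 16 h; evaporate; 4 (1.3 equiv), Cu(OTf)2 (30 mol %), pyridine (2 equiv), 4 Å MS, EtOAc–MeCN 1:1, O2 (1 atm), 65 °C, 24 h
Reagents that add atoms: bis(pinacolato)diboron, CC1(C)OB(OC1(C)C)B1OC(C)(C)C(C)(C)O1 (gives the Bpin group of 9; no atom of it stays in 10)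
Why: Proposed new method: a sterically governed C–H acyloxylation makes the depside aryl C–O bond directly from an arene C–H and a di-ortho-substituted benzoic acid; the iridium trisboryl catalyst can reach only C4–H of 8, because C3–H and C5–H each have an ortho neighbour, both positions ortho to the ester are blocked, and the mesityl C–H bonds lie between two methyl groups; the divalent copper carboxylate formed from Cu(OTf)2, 4 and pyridine then takes the unhindered, ester-activated aryl group from boron through a carboxylate-bridged Cu–O–B contact, a second divalent copper oxidises the aryl copper species to trivalent copper, C–O reductive elimination with the only coupling ligand present (the carboxylate of 4, since triflate does not couple and acetate, alcohol and free water are excluded) gives 10, and O2 returns monovalent copper to divalent copper; because the bond is made at the carboxylate oxygen, the crowding at the acyl carbon that slows ordinary depside acylation plays no part; the closest known reaction types are the Chan–Lam O-arylation of carboxylic acids with arylboronic acids and the one-pot iridium borylation/copper etherification of arenes, neither shown for in situ pinacol boronates with 2,6-disubstituted benzoic acids or for depsides.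

**Step 4**
Reactants: 10 2,4,6-trimethylbenzyl 4-[(2-heptyl-4,6-dimethoxybenzoyl)oxy]-2-heptyl-6-methoxybenzoate
Product: 11 4-[(2-heptyl-4,6-dimethoxybenzoyl)oxy]-2-heptyl-6-methoxybenzoic acid (target)
Conditions: H2 (1 atm), Pd/C (10 wt %), EtOAc, rt
Reagents that add atoms: none
Why: Catalytic hydrogenolysis cleaves the benzyl-type ester under neutral conditions, where the aryl ester, methyl ethers and alkyl chains are inert and neither depside cleavage nor decarboxylation can occur.

**Compound list**
1 | 2,4-dimethoxy-6-methylbenzoic acid | Cc1cc(OC)cc(OC)c1C(=O)O | starting material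
2 | 1-bromohexane | CCCCCCBr | starting material
3 | dilithiated dimethoxytoluic acid (lithium 2-(lithiomethyl)-4,6-dimethoxybenzoate) | [Li+].[Li+].[CH2-]c1cc(OC)cc(OC)c1C(=O)[O-] | intermediate
4 | 2-heptyl-4,6-dimethoxybenzoic acid | CCCCCCCc1cc(OC)cc(OC)c1C(=O)O | intermediate
5 | 2-methoxy-6-methylbenzoic acid | Cc1cccc(OC)c1C(=O)O | starting material
6 | dilithiated methoxytoluic acid (lithium 2-(lithiomethyl)-6-methoxybenzoate) | [Li+].[Li+].[CH2-]c1cccc(OC)c1C(=O)[O-] | intermediate
7 | lithium 2-heptyl-6-methoxybenzoate | [Li+].CCCCCCCc1cccc(OC)c1C(=O)[O-] | intermediate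
8 | 2,4,6-trimethylbenzyl 2-heptyl-6-methoxybenzoate | CCCCCCCc1cccc(OC)c1C(=O)OCc1c(C)cc(C)cc1C | intermediate
9 | aryl pinacol boronate (2,4,6-trimethylbenzyl 2-heptyl-6-methoxy-4-(4,4,5,5-tetramethyl-1,3,2-dioxaborolan-2-yl)benzoate) | CCCCCCCc1cc(B2OC(C)(C)C(C)(C)O2)cc(OC)c1C(=O)OCc1c(C)cc(C)cc1C | intermediate
10 | 2,4,6-trimethylbenzyl 4-[(2-heptyl-4,6-dimethoxybenzoyl)oxy]-2-heptyl-6-methoxybenzoate | CCCCCCCc1cc(OC(=O)c2c(CCCCCCC)cc(OC)cc2OC)cc(OC)c1C(=O)OCc3c(C)cc(C)cc3C | intermediate
11 | 4-[(2-heptyl-4,6-dimethoxybenzoyl)oxy]-2-heptyl-6-methoxybenzoic acid | CCCCCCCc1cc(OC(=O)c2c(CCCCCCC)cc(OC)cc2OC)cc(OC)c1C(=O)O | target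

**Step count**
Total steps: 4. Longest linear sequence: 3 (5 → 8 → 10 → 11). Step 1 is the convergent branch.

**Three steps most likely to fail**

**Step 3 (the proposed new step).**
- Risks: slow boron-to-copper transfer from the pinacol ester, phenol formation from adventitious water, protodeboronation, or biaryl formation.
- Fallback (known chemistry), setting out from 8: run the same iridium borylation to 9. Oxidise the crude boronate with aqueous H2O2 in THF, the established arene-to-phenol sequence, to 2,4,6-trimethylbenzyl 2-heptyl-4-hydroxy-6-methoxybenzoate F1.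
- Separately convert acid 4 with 1-chloro-N,N,2-trimethylpropenylamine in CH2Cl2 into 2-heptyl-4,6-dimethoxybenzoyl chloride F2.
- Join the two with Et3N and DMAP in CH2Cl2, the classical acyl C–O depside esterification. This comes back to the route at 10.

**Step 2.**
- Risks: incomplete dianion formation or alkylation, or sluggish O-alkylation of the lithium salt in the same flask, giving mixtures of esters.
- Fallback, setting out from 5: reverse the order and change the carbanion. Esterify first with 2,4,6-trimethylbenzyl chloride and K2CO3 in DMF to 2,4,6-trimethylbenzyl 2-methoxy-6-methylbenzoate F3.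
- Deprotonate this hindered ester with 1.1 equiv LiN(iPr)2 in THF at −78 °C to the o-toluate monoanion 2,4,6-trimethylbenzyl 2-(lithiomethyl)-6-methoxybenzoate F4.
- Alkylate it with 2. This comes back to the route at 8.

**Step 4.**
- Risk: slow hydrogenolysis, because both the acyl and the benzyl side of the ester are di-ortho-substituted.
- Fallback, setting out from 10: use ionic cleavage in place of surface catalysis, with CF3CO2H–CH2Cl2 (1:4) and Et3SiH (3 equiv) at 0 °C.
- The electron-rich trimethylbenzyl cation leaves by an SN1 path and is reduced by the silane before it can alkylate ring A. This comes back to the route at 11 and makes no compound outside the list (F0).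

**Further compounds**
F1 | step 3 | 2,4,6-trimethylbenzyl 2-heptyl-4-hydroxy-6-methoxybenzoate | CCCCCCCc1cc(O)cc(OC)c1C(=O)OCc1c(C)cc(C)cc1C
F2 | step 3 | 2-heptyl-4,6-dimethoxybenzoyl chloride | CCCCCCCc1cc(OC)cc(OC)c1C(=O)Cl
F3 | step 2 | 2,4,6-trimethylbenzyl 2-methoxy-6-methylbenzoate | Cc1cccc(OC)c1C(=O)OCc1c(C)cc(C)cc1C
F4 | step 2 | 2,4,6-trimethylbenzyl 2-(lithiomethyl)-6-methoxybenzoate | [Li+].[CH2-]c1cccc(OC)c1C(=O)OCc1c(C)cc(C)cc1C
F0 | step 4 | none | none
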